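**Strategy.** The seven-membered ring holds oxygen at C6, the C7=C8 alkene, the C9 ketone and a C10 methylene bonded to quaternary C1. This is the imprint of a divinylcyclopropane Cope rearrangement: a C5=C6/C8=C9 skipped diene around C7 and a new C1–C10 bond. A terpinen-4-ol-derived 1-vinylcyclopentene (C1–C7, with the C2 and C4 stereocentres) is joined to a siloxyvinyl diazoacetate (C8–C10) by rhodium-carbenoid cyclopropanation. The strained cis-divinylcyclopropane then rearranges, closing the seven-membered ring and setting C1 in the same operation. α-Face hydroboration of C5=C6 afterwards gives the trans ring fusion and the C6 carbinol together. The C8 ester serves for methylation and is then excised.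

Key step: step 8

Numbering used throughout (daucane): C1 quaternary ring-fusion carbon (methyl), C2 CH–OAc, C3 CH2, C4 C(OH)(isopropyl), C5 ring-fusion CH, C6 CH–O-aroyl, C7 =CH, C8 =C(CH3), C9 C=O, C10 CH2. β is the face of the C1 methyl.

Assumption: (S)-(+)-terpinen-4-ol is taken as commercial in high enantiomeric purity.

**Route**

Step 1
Reactants: 1 (S)-(+)-terpinen-4-ol
Product: 2 (1R,5R)-2-methyl-5-(propan-2-yl)cyclohex-2-ene-1,5-diol
Conditions: SeO2 (0.3 equiv), t-BuOOH (2.5 equiv), salicylic acid (cat.), CH2Cl2, 23 °C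
Reagents that add atoms: tert-butyl hydroperoxide, CC(C)(C)OO
Why: Riley allylic hydroxylation (ene reaction, then [2,3]-shift) should attack the ring CH2 next to the methyl-bearing alkene carbon and deliver oxygen pseudo-axially, trans to the equatorial isopropyl group and therefore cis to the tertiary hydroxyl, by analogy with the limonene to trans-carveol case.

Step 2
Reactants: 2 (1R,5R)-2-methyl-5-(propan-2-yl)cyclohex-2-ene-1,5-diol
Product: 3 (1R,5R)-5-hydroxy-2-methyl-5-(propan-2-yl)cyclohex-2-en-1-yl acetate
Conditions: Ac2O (1.2 equiv), pyridine, DMAP (cat.), CH2Cl2, 0 °C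
Reagents that add atoms: acetic anhydride, CC(=O)OC(C)=O
Why: Nucleophile-catalysed acylation takes the secondary allylic hydroxyl and leaves the hindered tertiary one, so the final C2 acetate is in place from here on.

Step 3
Reactants: 3 (1R,5R)-5-hydroxy-2-methyl-5-(propan-2-yl)cyclohex-2-en-1-yl acetate
Product: 4 (1R,5R)-2-methyl-5-(propan-2-yl)-5-(triethylsilyloxy)cyclohex-2-en-1-yl acetate
Conditions: Et3SiOTf, 2,6-lutidine, CH2Cl2, 0 to 23 °C
Reagents that add atoms: triethylsilyl trifluoromethanesulfonate, CC[Si](CC)(CC)OS(=O)(=O)C(F)(F)F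
Why: Silyl triflate silylation of the tertiary alcohol blocks retro-aldol cleavage in step 5 and O–H insertion of the carbenoid in step 8.

Step 4
Reactants: 4 (1R,5R)-2-methyl-5-(propan-2-yl)-5-(triethylsilyloxy)cyclohex-2-en-1-yl acetate
Product: 6 (3S,5R)-5-acetoxy-6-oxo-3-(propan-2-yl)-3-(triethylsilyloxy)heptanal, via ozonide 5 (not isolated)
Conditions: O3, CH2Cl2, −78 °C; then PPh3, −78 to 23 °C
Reagents that add atoms: ozone, [O-][O+]=O
Why: Ozonolysis with reductive work-up cleaves the only alkene to the methyl ketone and the aldehyde without touching either stereocentre.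

Step 5
Reactants: 6 (3S,5R)-5-acetoxy-6-oxo-3-(propan-2-yl)-3-(triethylsilyloxy)heptanal
Product: 7 (1R,4R)-3-formyl-2-methyl-4-(propan-2-yl)-4-(triethylsilyloxy)cyclopent-2-en-1-yl acetate
Conditions: Bn2NH·CF3CO2H (0.3 equiv), toluene, 50 °C
Reagents that add atoms: none
Why: Amine-catalysed intramolecular aldol condensation: the aldehyde-derived enamine attacks the α-acetoxy ketone in a 5-exo sense and the tertiary aldol hydroxyl is lost with acid assistance to give the tetrasubstituted enal, the silyl ether on the other side of C5 being the poorer leaving group.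

Step 6
Reactants: 7 (1R,4R)-3-formyl-2-methyl-4-(propan-2-yl)-4-(triethylsilyloxy)cyclopent-2-en-1-yl acetate
Product: 8 (1R,4R)-3-ethenyl-2-methyl-4-(propan-2-yl)-4-(triethylsilyloxy)cyclopent-2-en-1-yl acetate
Conditions: Ph3PCH3Br, KOt-Bu, THF, 0 °C
Reagents that add atoms: methyltriphenylphosphonium bromide, C[P+](c1ccccc1)(c1ccccc1)c1ccccc1.[Br-]
Why: Wittig methylenation of the aldehyde is much faster than attack of the ylide on the hindered acetate and gives the 1-vinylcyclopentene.

Step 7
Reactants: 9 ethyl 2-diazo-3-oxobutanoate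
Product: 10 ethyl 3-(tert-butyldimethylsilyloxy)-2-diazobut-3-enoate
Conditions: t-BuMe2SiOTf, Et3N, CH2Cl2, 0 °C
Reagents that add atoms: tert-butyldimethylsilyl trifluoromethanesulfonate, CC(C)(C)[Si](C)(C)OS(=O)(=O)C(F)(F)F
Why: Soft enolisation and O-silylation of the acetyl group gives the siloxyvinyl diazoacetate, a donor/acceptor carbenoid precursor.

Step 8
Reactants: 8 (1R,4R)-3-ethenyl-2-methyl-4-(propan-2-yl)-4-(triethylsilyloxy)cyclopent-2-en-1-yl acetate; 10 ethyl 3-(tert-butyldimethylsilyloxy)-2-diazobut-3-enoate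
Product: 12 hydroazulene diene ester (C5=C6 and C8=C9 double bonds; 1β-methyl; 2α-acetoxy; 4α-triethylsilyloxy; 4β-isopropyl; 8-ethoxycarbonyl; 9-tert-butyldimethylsilyloxy), via cis-divinylcyclopropane 11 (not isolated)
Conditions: Rh2(R-PTAD)4 (dirhodium tetrakis[(R)-N-phthaloyl-1-adamantylglycinate], 1 mol %), 10 added slowly, hexanes, −20 to 23 °C; then toluene, 110 °C
Reagents that add atoms: none
Why: The rhodium carbenoid from 10 should cyclopropanate the terminal C6=C7 vinyl group of 8 (asynchronous concerted [2+1]; the tetrasubstituted ring alkene is too hindered), and a donor/acceptor carbenoid places the cyclopentenyl group cis to the siloxyvinyl group, giving cis-divinylcyclopropane 11. Heating then drives the strain-releasing Cope rearrangement through the boat transition state with both alkenyl groups endo: the C6–C8 bond breaks, the C1–C10 bond forms, and the seven-membered ring is closed by this [3,3]-sigmatropic shift (the three-membered ring is closed by the cheletropic carbenoid addition and consumed again). This is the known tandem cyclopropanation/Cope formal [4+3] cycloaddition of vinyl diazoacetates with dienes. The only new stereocentre that is kept is quaternary C1: the shift is suprafacial on the ring alkene, and the face of C1 that meets C10 is fixed by the configuration of C6 and C8 in 11, which the chiral rhodium carboxylate sets (reagent control; this catalyst enantiomer is chosen by analogy with the (1S,2R) sense known for Rh2(S-DOSP)4, and the mirror-image catalyst would lead to the C1 epimer). The step needs site selectivity for the vinyl group, the cis geometry of 11 and bond formation on the α face of C1 (C10 cis to the C2 acetate); the steric difference between the two alkenes, the inherent diastereoselectivity of the carbenoid and catalyst control should secure them. The methyl on C1 is the inward substituent in the boat, so the shift is expected to need heat rather than room temperature.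

Step 9
Reactants: 12 hydroazulene diene ester
Product: 14 6α-alcohol (5α-H, trans ring fusion; C8=C9 silyl enol ether ester retained), via alkylborane 13 (not isolated)
Conditions: BH3·SMe2 (2 equiv), THF, 0 to 23 °C; then 30 % H2O2, aq. NaOAc, 0 to 23 °C
Reagents that add atoms: hydrogen peroxide, OO
Why: Hydroboration–oxidation: borane adds syn across the trisubstituted C5=C6 alkene with boron at C6 (less substituted, remote from the allylic C4 oxygen) from the α face, opposite the C1 methyl and the C4 isopropyl group, so 5α-H and 6α-OH arise together, while the tetrasubstituted push–pull enol ether and the esters react more slowly.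

Step 10
Reactants: 14 6α-alcohol; 15 4-(methoxymethoxy)benzoic acid
Product: 16 6α-[4-(methoxymethoxy)benzoyloxy] ester of 14
Conditions: DCC, DMAP, CH2Cl2, 23 °C
Reagents that add atoms: none
Why: Steglich esterification acylates the only free hydroxyl, and doing so now prevents later lactonisation of the C6 oxygen onto the C8 ester.

Step 11
Reactants: 16 6α-[4-(methoxymethoxy)benzoyloxy] ester of 14
Product: 17 ethyl 8-methyl-9-oxo ester (C8 quaternary, both epimers; silyl ether at C4 retained)
Conditions: Bu4NF (1.1 equiv), MeI (5 equiv), THF, −20 to 0 °C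
Reagents that add atoms: iodomethane, CI
Why: Fluoride cleaves the silyl enol ether (a β-keto ester enolate leaves silicon easily) much faster than the hindered tertiary triethylsilyl ether, and the ammonium enolate is C-methylated at C8 (fluoride-mediated enolate alkylation); the C8 configuration does not matter because C8 becomes trigonal in step 13.

Step 12
Reactants: 17 ethyl 8-methyl-9-oxo ester
Product: 18 8-methyl-9-ketone (C8 epimers)
Conditions: LiCl, H2O, DMSO, 150 °C
Reagents that add atoms: none
Why: Krapcho dealkoxycarbonylation removes the ethoxycarbonyl group of the α,α-disubstituted β-keto ester under neutral conditions that the acetate, the aryl ester and the acetal should survive.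

Step 13
Reactants: 18 8-methyl-9-ketone
Product: 19 4-O-triethylsilyl, 4'-O-methoxymethyl derivative of the target (C7=C8 enone)
Conditions: IBX (2 equiv), DMSO, 70 °C
Reagents that add atoms: none
Why: IBX dehydrogenation of the ketone through its enol can give an alkene only on the C8 side because C1 is quaternary, so the C7=C8 enone should form.

Step 14
Reactants: 19 4-O-triethylsilyl, 4'-O-methoxymethyl derivative of the target
Product: 20 [(1R,3R,3aR,4R,8aS)-1-acetoxy-3-hydroxy-6,8a-dimethyl-7-oxo-3-(propan-2-yl)-1,2,3,3a,4,7,8,8a-octahydroazulen-4-yl] 4-hydroxybenzoate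
Conditions: 2 M aq. HCl, THF, 23 to 40 °C
Reagents that add atoms: none
Why: Acid hydrolysis removes the methoxymethyl acetal from the phenol and the triethylsilyl ether from the tertiary alcohol in one operation, while both carboxylic esters and the enone should be stable to dilute aqueous acid at this temperature.

**Compound list**

1 | (S)-(+)-terpinen-4-ol, (1S)-4-methyl-1-(propan-2-yl)cyclohex-3-en-1-ol | CC1=CC[C@](O)(C(C)C)CC1 | starting material
2 | (1R,5R)-2-methyl-5-(propan-2-yl)cyclohex-2-ene-1,5-diol (hydroxyls cis) | CC1=CC[C@](O)(C(C)C)C[C@H]1O | intermediate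
3 | (1R,5R)-5-hydroxy-2-methyl-5-(propan-2-yl)cyclohex-2-en-1-yl acetate | CC1=CC[C@](O)(C(C)C)C[C@H]1OC(C)=O | intermediate
4 | (1R,5R)-2-methyl-5-(propan-2-yl)-5-(triethylsilyloxy)cyclohex-2-en-1-yl acetate | CC1=CC[C@](O[Si](CC)(CC)CC)(C(C)C)C[C@H]1OC(C)=O | intermediate
5 | secondary ozonide (1,2,4-trioxolane) of 4, mixture at the two trioxolane carbons | CC12OOC(O1)C[C@](O[Si](CC)(CC)CC)(C(C)C)C[C@H]2OC(C)=O | intermediate
6 | (3S,5R)-5-acetoxy-6-oxo-3-(propan-2-yl)-3-(triethylsilyloxy)heptanal | CC(=O)[C@H](OC(C)=O)C[C@@](O[Si](CC)(CC)CC)(C(C)C)CC=O | intermediate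
7 | (1R,4R)-3-formyl-2-methyl-4-(propan-2-yl)-4-(triethylsilyloxy)cyclopent-2-en-1-yl acetate | CC1=C(C=O)[C@](O[Si](CC)(CC)CC)(C(C)C)C[C@H]1OC(C)=O | intermediate
8 | (1R,4R)-3-ethenyl-2-methyl-4-(propan-2-yl)-4-(triethylsilyloxy)cyclopent-2-en-1-yl acetate | CC1=C(C=C)[C@](O[Si](CC)(CC)CC)(C(C)C)C[C@H]1OC(C)=O | intermediate
9 | ethyl 2-diazo-3-oxobutanoate | CCOC(=O)C(=[N+]=[N-])C(C)=O | starting material
10 | ethyl 3-(tert-butyldimethylsilyloxy)-2-diazobut-3-enoate | CCOC(=O)C(=[N+]=[N-])C(=C)O[Si](C)(C)C(C)(C)C | intermediate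
11 | ethyl (1S,2R)-2-[(3R,5R)-3-acetoxy-2-methyl-5-(propan-2-yl)-5-(triethylsilyloxy)cyclopent-1-en-1-yl]-1-[1-(tert-butyldimethylsilyloxy)ethenyl]cyclopropane-1-carboxylate | CCOC(=O)[C@@]1(C(=C)O[Si](C)(C)C(C)(C)C)C[C@@H]1C2=C(C)[C@H](OC(C)=O)C[C@@]2(O[Si](CC)(CC)CC)C(C)C | intermediate
12 | hydroazulene diene ester: C5=C6 and C8=C9 double bonds, 1β-methyl, 2α-acetoxy, 4α-triethylsilyloxy, 4β-isopropyl, 8-ethoxycarbonyl, 9-tert-butyldimethylsilyloxy | CC(=O)O[C@@H]1C[C@@](O[Si](CC)(CC)CC)(C(C)C)C2=CCC(C(=O)OCC)=C(O[Si](C)(C)C(C)(C)C)C[C@]12C | intermediate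
13 | alkylborane from 12: 6α-BH2, 5α-H | CC(=O)O[C@@H]1C[C@@](O[Si](CC)(CC)CC)(C(C)C)[C@H]2[C@H](B)CC(C(=O)OCC)=C(O[Si](C)(C)C(C)(C)C)C[C@]12C | intermediate
14 | 6α-alcohol: 5α-H (trans ring fusion), 6α-OH, other groups as in 12 | CC(=O)O[C@@H]1C[C@@](O[Si](CC)(CC)CC)(C(C)C)[C@H]2[C@H](O)CC(C(=O)OCC)=C(O[Si](C)(C)C(C)(C)C)C[C@]12C | intermediate
15 | 4-(methoxymethoxy)benzoic acid | COCOc1ccc(cc1)C(O)=O | starting material
16 | 6α-[4-(methoxymethoxy)benzoyloxy] ester of 14 | CC(=O)O[C@@H]1C[C@@](O[Si](CC)(CC)CC)(C(C)C)[C@H]2[C@H](OC(=O)c3ccc(OCOC)cc3)CC(C(=O)OCC)=C(O[Si](C)(C)C(C)(C)C)C[C@]12C | intermediate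
17 | ethyl 8-methyl-9-oxo ester (C8 quaternary, both epimers), other groups as in 16 | CC(=O)O[C@@H]1C[C@@](O[Si](CC)(CC)CC)(C(C)C)[C@H]2[C@H](OC(=O)c3ccc(OCOC)cc3)CC(C)(C(=O)OCC)C(=O)C[C@]12C | intermediate
18 | 8-methyl-9-ketone (C8 epimers), other groups as in 16 | CC(=O)O[C@@H]1C[C@@](O[Si](CC)(CC)CC)(C(C)C)[C@H]2[C@H](OC(=O)c3ccc(OCOC)cc3)CC(C)C(=O)C[C@]12C | intermediate
19 | 4-O-triethylsilyl, 4'-O-methoxymethyl derivative of 20 (C7=C8 enone) | CC(=O)O[C@@H]1C[C@@](O[Si](CC)(CC)CC)(C(C)C)[C@H]2[C@H](OC(=O)c3ccc(OCOC)cc3)C=C(C)C(=O)C[C@]12C | intermediate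
20 | [(1R,3R,3aR,4R,8aS)-1-acetoxy-3-hydroxy-6,8a-dimethyl-7-oxo-3-(propan-2-yl)-1,2,3,3a,4,7,8,8a-octahydroazulen-4-yl] 4-hydroxybenzoate | CC(=O)O[C@@H]1C[C@@](O)(C(C)C)[C@H]2[C@H](OC(=O)c3ccc(O)cc3)C=C(C)C(=O)C[C@]12C | target

**Step count.** Total: 14 steps. Longest linear sequence: 13 steps (steps 1–6 and 8–14); step 7 is a one-step side branch.

**Steps most likely to fail**

Step 8. The [3,3] shift may stall because the C1 methyl points into the boat transition state, so that cis–trans isomerisation of the cyclopropane competes, and facial control at C1 may erode if substrate and catalyst are mismatched. The fallback sets out from 7 and comes back at 19; it lets the C2 oxygen deliver C10 through a temporary ring and closes the seven-membered ring by metathesis. Methanolysis of the acetate (K2CO3, MeOH) would give hydroxy enal F1. NBS and 2-methoxy-3-methylbuta-1,3-diene would give bromoketal F2. Ueno–Stork 5-exo radical cyclisation onto the enal β-carbon (Bu3SnH, AIBN, benzene, 80 °C), followed by DBU equilibration of the formyl group to the convex β face, would give the cis-fused bicyclic ketal aldehyde F3 with C10 necessarily cis to the C2 oxygen. Vinylzinc addition under control of a chiral amino alcohol ligand would give allylic alcohol F4. DCC coupling with 15 would give ester F5. PPTS in wet acetone would open the ketal to hydroxy enone F6, and Ac2O/pyridine would give dienone acetate F7. Ring-closing metathesis with the second-generation Hoveyda–Grubbs catalyst (toluene, 80 °C) would then form the C7=C8 bond and give 19.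

Step 1. The allylic oxidation may lose regio- and stereocontrol: attack at the methyl group, over-oxidation to the enone, or delivery of oxygen to the face trans to the tertiary hydroxyl. The fallback sets out from 1 and comes back at 3; it sets the carbinol by reduction and inversion instead. The oxidation is pushed through to the ketone (SeO2, t-BuOOH, then MnO2) to give hydroxy enone F8. Luche reduction (NaBH4, CeCl3·7H2O, MeOH) should deliver hydride axially and give the trans diol F9. Mitsunobu inversion of the secondary allylic carbinol with acetic acid (PPh3, DIAD) would give cis acetate 3 directly.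

Step 13. The dehydrogenation may fail through slow enolisation of the hindered α-methine, oxidative loss of the triethylsilyl ether, or over-oxidation to a dienone. The fallback sets out from 18 and comes back at 19 by a Saegusa–Ito sequence. Me3SiOTf and Et3N would give the more substituted trimethylsilyl enol ether F10, and Pd(OAc)2 in MeCN would give 19. The regioisomeric enol ether cannot undergo β-hydride elimination, because C1 is quaternary, and would return 18 on work-up.

Further compounds
F1 | step 8 | (3R,5R)-3-hydroxy-2-methyl-5-(propan-2-yl)-5-(triethylsilyloxy)cyclopent-1-ene-1-carbaldehyde | CC1=C(C=O)[C@](O[Si](CC)(CC)CC)(C(C)C)C[C@H]1O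
F2 | step 8 | (3R,5R)-3-[(1-bromo-2-methoxy-3-methylbut-3-en-2-yl)oxy]-2-methyl-5-(propan-2-yl)-5-(triethylsilyloxy)cyclopent-1-ene-1-carbaldehyde (ketal carbon epimers) | CC1=C(C=O)[C@](O[Si](CC)(CC)CC)(C(C)C)C[C@H]1OC(CBr)(OC)C(C)=C
F3 | step 8 | cis-fused bicyclic ketal aldehyde: C10 and the C2 oxygen joined on the α face through the C9 ketal carbon (methoxy, isopropenyl), 1β-methyl, 5β-formyl, 4α-triethylsilyloxy, 4β-isopropyl | COC1(C(C)=C)C[C@@]2(C)[C@H](C=O)[C@](O[Si](CC)(CC)CC)(C(C)C)C[C@H]2O1
F4 | step 8 | (R)-configured C6 vinyl carbinol from F3 | COC1(C(C)=C)C[C@@]2(C)[C@H]([C@H](O)C=C)[C@](O[Si](CC)(CC)CC)(C(C)C)C[C@H]2O1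
F5 | step 8 | 4-(methoxymethoxy)benzoate of F4 | COC1(C(C)=C)C[C@@]2(C)[C@H]([C@H](OC(=O)c3ccc(OCOC)cc3)C=C)[C@](O[Si](CC)(CC)CC)(C(C)C)C[C@H]2O1
F6 | step 8 | hydroxy enone: cyclopentane with 2α-hydroxyl, 1β-methyl, 1α-(3-methyl-2-oxobut-3-enyl), 5β-[1-aroyloxyprop-2-enyl], 4α-triethylsilyloxy, 4β-isopropyl | O[C@@H]1C[C@@](O[Si](CC)(CC)CC)(C(C)C)[C@@H]([C@H](OC(=O)c2ccc(OCOC)cc2)C=C)[C@]1(C)CC(=O)C(C)=C
F7 | step 8 | 2-O-acetate of F6 | CC(=O)O[C@@H]1C[C@@](O[Si](CC)(CC)CC)(C(C)C)[C@@H]([C@H](OC(=O)c2ccc(OCOC)cc2)C=C)[C@]1(C)CC(=O)C(C)=C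
F8 | step 1 | (R)-5-hydroxy-2-methyl-5-(propan-2-yl)cyclohex-2-en-1-one | CC1=CC[C@](O)(C(C)C)CC1=O
F9 | step 1 | (1S,5R)-2-methyl-5-(propan-2-yl)cyclohex-2-ene-1,5-diol (hydroxyls trans) | CC1=CC[C@](O)(C(C)C)C[C@@H]1O
F10 | step 13 | C8=C9 trimethylsilyl enol ether of 18 | CC(=O)O[C@@H]1C[C@@](O[Si](CC)(CC)CC)(C(C)C)[C@H]2[C@H](OC(=O)c3ccc(OCOC)cc3)CC(C)=C(O[Si](C)(C)C)C[C@]12C
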